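Compound numbers refer to the compound list after the steps. Flavanone numbering is used for the target (O1, C2, C3, C4, C4a, C5–C8, C8a; side chain C1''–C2''), pyranone numbering for the ring-C building block (O1, C2–C6).

## Analysis of the target

Leachianone A (28) is a (2S)-flavanone: a chroman-4-one (rings A and C) with a 4-hydroxy-2-methoxyphenyl group (ring B) at C2. Ring A carries free hydroxyls at C5 and C7 and a lavandulyl chain, CH2–CH(isopropenyl)–CH2–CH=CMe2, at C8. The two stereocentres, C2 (S) and C2'' (R), are separated by six bonds and a flat arene, so neither can direct the other and each needs its own source. C2 is a benzylic ether carbon β to the ketone, so base, and more slowly acid, opens ring C to the chalcone and racemises it. The side chain holds a 1,1-disubstituted and a trisubstituted alkene next to the C7 hydroxyl, so acid closes a chroman, and hydrogenation and strong electrophiles are excluded. The main difficulty is regiochemical: C6 and C8 of a 5,7-dioxygenated chromanone are electronically alike, and lavandulyl is a homoallylic, β-branched alkyl group that neither a Claisen-type transfer nor direct C-alkylation places reliably. The plan rests on the position of C8 between C7 and C8a, the carbon that carries O1. If C5–C8 arrive as one four-carbon unit whose terminal carbon already bears the side chain, and this unit is joined to the C4a=C8a bond of an existing ring C, C8 cannot be confused with C6.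

## Retrosynthetic reasoning

28 to 27: the last bond cut is the O–Si bond at the 4'-oxygen. A silyl ether is used at this single position because it comes off under buffered, nearly neutral conditions. An acid-labile group would expose the C7 hydroxyl and the side-chain alkenes of 28 to chroman-forming conditions, and a base-labile one would invite opening of ring C.

27 to 8 and 23: ring A is cut at C4a–C5 and C8–C8a. This is the only pair of cuts that leaves O1 attached to C8a in one fragment (pyranone 8) and the side chain attached to the future C8 in the other (diene 23). The forward reaction is a Diels–Alder addition of 23 across the C5=C6 bond of 8. The sulfinyl group of 8 activates that alkene. In adduct 24 it leaves together with the C8a hydrogen by thermal syn-elimination, which gives 25. The C8a hydrogen of 24 is not acidic, so a leaving group that needs base would not serve. The methoxy group at the former ketene acetal carbon is then expelled to give the arene 26, and hydrolysis of the two trimethylsilyl ethers gives 27. Both stereocentres pass through unchanged.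

8 to 7 to 6 to 5: the S–O, C5–S and C5–I bonds are cut in turn. C5 of 5 is functionalised only after C2 is in place, so the asymmetric step is run on the simplest substrate. The route goes through iodide 6 because ring B of 5 is itself a good nucleophile toward sulfur electrophiles. Iodination under amine conditions is selective for the enone, and the C–S bond is then made by a neutral transition-metal coupling that cannot touch C2.

5 to 2 and 3: ring C is cut at C2–C3 and O1–C6, a hetero-Diels–Alder disconnection to aldehyde 2 and Danishefsky's diene 3. It creates C2 under catalyst control and delivers the enone oxidation level directly. 2 is the silyl ether of commercial phenol 1.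

23 to 21 to 20 to 17 and 18: the two O–Si bonds of 23 lead back to β-keto ester 20, and the C4–C5 bond of 20 is cut to the dianion of methyl acetoacetate (18) and iodide 17. The terminal carbon of the acetoacetate unit becomes C8 of ring A and so carries the side chain into the right place before any arene exists.

17 to 16 to 15 to 12 and 13, 12 to 9 and 10: the iodide comes from (S)-lavandulol 16. Its stereocentre is traced to the α-prenylation of the dienolate of imide 12 with bromide 13 under control of auxiliary 9, which is then removed by reduction. This sets C2'' by a predictable facial rule instead of relying on a resolution of uncertain selectivity. Descriptors change along the series (S in 15–17 and 20, R in 23 and 28) through CIP priority only; the spatial arrangement is constant.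

## Alternatives that were turned down

Alternative 1: the disconnection is the C1''–C2'' bond, made on a ring-A building block with carbene catalysis creating the side-chain stereocentre.
- Forward key step: fluoride desilylates benzyl bromide A2, tert-butyl[2-(bromomethyl)-3,5-bis(methoxymethoxy)phenoxy]dimethylsilane, and loss of bromide gives an ortho-quinone methide. A chiral triazolium-derived carbene is acylated by acyl imidazole A3, 1-(imidazol-1-yl)-5-methylhex-4-en-1-one, and deprotonated to an azolium enolate. Its α-carbon adds to the methide carbon and the phenoxide lactonises, releasing the carbene and giving dihydrocoumarin A1, (3R)-5,7-bis(methoxymethoxy)-3-(3-methylbut-2-enyl)chroman-2-one.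
- For it: C2'' is set catalytically, and the C–C bond is made by conjugate addition, not by substitution at a β-branched iodide. Ring A is still symmetric at that stage, and the lactone oxygen marks the future O1.
- Against it: the lactone carbonyl of A1 must become the isopropenyl group. Throughout that conversion C2'' is α to a carbonyl or next to a tertiary cation, so epimerisation and formation of the tetrasubstituted alkene threaten the centre the step was meant to set. The trioxygenated methide is a stabilised, weak electrophile, and an unbranched aliphatic azolium enolate lacks the aryl group that usually organises such enolates. After A1 the flavanone is still missing: acylation of ring A, condensation with the B-ring aldehyde, and an enantioselective, reversible oxa-Michael closure for C2, roughly ten further operations.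
- Comparison: on the side-chain stereocentre this plan is stronger (a catalyst against steps 6–8 with a stoichiometric auxiliary). The chosen route offers ring A, its regiochemistry and its junction to ring C in one convergent step, with C2 made catalytically on a small molecule and never exposed as a chalcone.

Alternative 2: the disconnection is O1–C2 and C3–C4, ring C by cycloaddition.
- Forward key step: salicylaldehyde A5, 4,6-bis(tert-butyldimethylsilyloxy)-2-hydroxy-3-[(2R)-lavandulyl]benzaldehyde, an orthoformate and a chiral N-triflylphosphoramide give a 4-methoxy ortho-quinone methide paired with the chiral anion. It adds styrene A6, tert-butyl(3-methoxy-4-vinylphenoxy)dimethylsilane, C3–C4 first and O1–C2 second, to give flavan A4, the (2S,4S)-4-methoxy-8-lavandulylflavan tris(tert-butyldimethylsilyl) ether.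
- For it: ring C and C2 are made in one catalytic, convergent step from two arenes, with no sulfur chemistry and no chalcone.
- Against it: A5 is a hexasubstituted arene that already needs lavandulyl at a defined position, so the central problem is moved to the starting material and not solved. A strong Brønsted acid meets the side-chain alkenes, a free phenol and an electron-rich styrene, so hydroalkoxylation and cationic oligomerisation compete. The electron-rich ring A lowers the electrophilicity of the methide. After A4 the C4 methoxy group must be hydrolysed and oxidised to the ketone and three silyl ethers removed, and the C4 stereocentre is discarded.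
- Comparison: it is stronger in how directly it sets C2 together with ring C. The chosen route removes the need for any regiodefined lavandulyl arene, because the arene is made with the side chain already in place.

Alternative 3: the disconnection is the aryl ether bond O1–C8a.
- Forward key step: zerovalent palladium carrying a bulky dialkylbiarylphosphine inserts into the C8a–Br bond of bromo alcohol A8, the (1S,3S)-3-silyloxy-1-arylpropan-1-ol bearing the 2-bromo-3-lavandulyl-4,6-bis(methoxymethoxy)phenyl group at C3. A carbonate base forms the palladium alkoxide and reductive elimination closes ring C, giving A7, the (2S,4S)-8-lavandulylflavan-4-ol silyl ether with three methoxymethyl ethers.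
- For it: the reaction type is established for chromans. The bromine fixes the regiochemistry absolutely, and C2 comes from acyclic asymmetric chemistry and is not touched, since the bond forms at oxygen.
- Against it: the bromide is flanked by two ortho substituents on a very electron-rich ring, so oxidative addition and reductive elimination are both slow. That leaves time for β-hydride elimination of the secondary benzylic alkoxide, which gives ketone and debrominated arene. A8 is again a hexasubstituted benzene with lavandulyl next to bromine. After A7 there remain desilylation, oxidation at C4 and acidic removal of three acetals in the presence of the side chain and the C7 hydroxyl.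
- Comparison: its key step carries less intrinsic risk than a cycloaddition to a donor-substituted alkene, and that is conceded. The chosen route offers a much shorter sequence, no pre-built hexasubstituted arene and an acid-free end.

Key step: step 13

Assumption: with aldehyde 2 the catalyst formed from Ti(OiPr)4 and (S)-BINOL directs the diene to the Si face, as in additions to simple aryl aldehydes; if the first run shows the opposite sense, (R)-BINOL is used and nothing else changes.

Remark: sulfoxide 8 is carried as the mixture of its two sulfur epimers, since sulfur is lost in step 13.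

## Route

Step 1
Reactants: 1 4-hydroxy-2-methoxybenzaldehyde
Product: 2 4-(tert-butyldimethylsilyloxy)-2-methoxybenzaldehyde
Conditions: TBSCl, imidazole, DMF, rt
Reagents that add atoms: tert-butyldimethylsilyl chloride, CC(C)(C)[Si](C)(C)Cl
Why: Standard silylation of a phenol; the aryl silyl ether tolerates the Lewis acid, brief TFA, iodine, the coupling and the peracid that follow, and is the only group left to remove at the end.

Step 2
Reactants: 2 4-(tert-butyldimethylsilyloxy)-2-methoxybenzaldehyde, 3 (E)-1-methoxy-3-(trimethylsilyloxy)buta-1,3-diene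
Product: 5 (2S)-2-[4-(tert-butyldimethylsilyloxy)-2-methoxyphenyl]-2,3-dihydro-4H-pyran-4-one, via Mukaiyama aldol adduct 4 (not isolated)
Conditions: Ti(OiPr)4 (10 mol%), (S)-BINOL (20 mol%), 4 Å MS, Et2O, −20 °C; then TFA, CH2Cl2, 0 °C
Reagents that add atoms: none
Why: Catalytic asymmetric hetero-Diels–Alder reaction by the Mukaiyama aldol and cyclisation pathway: the complex from Ti(OiPr)4 and (S)-BINOL activates the aldehyde, the diene terminus adds to its Si face to give 4, and TFA closes the ring by oxa-Michael addition and loss of methanol. C2 (S) is set by the catalyst alone.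

Step 3
Reactants: 5 (2S)-2-[4-(tert-butyldimethylsilyloxy)-2-methoxyphenyl]-2,3-dihydro-4H-pyran-4-one
Product: 6 (2S)-2-[4-(tert-butyldimethylsilyloxy)-2-methoxyphenyl]-5-iodo-2,3-dihydro-4H-pyran-4-one
Conditions: I2, pyridine, CH2Cl2, 0 °C → rt
Reagents that add atoms: iodine, II
Why: α-Iodination of a β-alkoxy enone with iodine and pyridine; the amine-bound iodine reacts at the enol-ether carbon C5 and leaves the electron-rich ring B and the C3 methylene alone, so C2 is not at risk.

Step 4
Reactants: 6 (2S)-2-[4-(tert-butyldimethylsilyloxy)-2-methoxyphenyl]-5-iodo-2,3-dihydro-4H-pyran-4-one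
Product: 7 (2S)-2-[4-(tert-butyldimethylsilyloxy)-2-methoxyphenyl]-5-(phenylsulfanyl)-2,3-dihydro-4H-pyran-4-one
Conditions: PhSSnBu3, Pd(PPh3)4 (5 mol%), toluene, 90 °C
Reagents that add atoms: tributyl(phenylsulfanyl)stannane, CCCC[Sn](CCCC)(CCCC)Sc1ccccc1
Why: Migita carbon–sulfur coupling of a vinyl iodide with a tin thiolate: oxidative addition into the activated C–I bond, tin-to-palladium transfer of the thiolate and reductive elimination. No base and no free thiolate are present, so neither retro-oxa-Michael opening nor thiolate addition to C6 can compete.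

Step 5
Reactants: 7 (2S)-2-[4-(tert-butyldimethylsilyloxy)-2-methoxyphenyl]-5-(phenylsulfanyl)-2,3-dihydro-4H-pyran-4-one
Product: 8 (2S)-2-[4-(tert-butyldimethylsilyloxy)-2-methoxyphenyl]-5-(phenylsulfinyl)-2,3-dihydro-4H-pyran-4-one (both sulfur epimers)
Conditions: mCPBA (1.0 equiv), CH2Cl2, −78 → −40 °C
Reagents that add atoms: 3-chloroperoxybenzoic acid, O=C(OO)c1cccc(Cl)c1
Why: Sulfide-to-sulfoxide oxidation with one equivalent of peracid at low temperature; sulfur is far more nucleophilic than the carbonyl-deactivated enol ether, and the sulfur configuration is irrelevant.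

Step 6
Reactants: 9 (4S)-4-benzyl-1,3-oxazolidin-2-one, 10 3-methylbut-2-enoyl chloride
Product: 12 (4S)-4-benzyl-3-(3-methylbut-2-enoyl)-1,3-oxazolidin-2-one, via lithium oxazolidinide 11 (not isolated)
Conditions: n-BuLi, THF, −78 °C; then 10, −78 → 0 °C
Reagents that add atoms: none
Why: N-Acylation of the lithiated Evans auxiliary with an acid chloride; at −78 °C the acyl chloride is not isomerised through the vinylketene.

Step 7
Reactants: 12 (4S)-4-benzyl-3-(3-methylbut-2-enoyl)-1,3-oxazolidin-2-one, 13 1-bromo-3-methylbut-2-ene
Product: 15 (4S)-4-benzyl-3-[(2S)-5-methyl-2-(prop-1-en-2-yl)hex-4-enoyl]-1,3-oxazolidin-2-one, via sodium dienolate 14 (not isolated)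
Conditions: NaHMDS, THF, −78 °C; then 13, −78 → −40 °C
Reagents that add atoms: none
Why: Evans alkylation in its deconjugative form: γ-deprotonation gives the chelated (Z)-dienolate 14 (the E isomer suffers allylic strain with the auxiliary), which is alkylated at the α-carbon on the face away from the benzyl group. With the (4S)-auxiliary this gives the (2S)-acyl centre, the future C2''; the product is not re-deprotonated at this temperature, so it neither epimerises nor reconjugates.

Step 8
Reactants: 15 (4S)-4-benzyl-3-[(2S)-5-methyl-2-(prop-1-en-2-yl)hex-4-enoyl]-1,3-oxazolidin-2-one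
Product: 16 (S)-lavandulol, (2S)-5-methyl-2-(prop-1-en-2-yl)hex-4-en-1-ol
Conditions: LiBH4, MeOH (1 equiv), Et2O, 0 °C
Reagents that add atoms: none
Why: Reductive cleavage of the N-acyl oxazolidinone at the exocyclic carbonyl; hydride conditions avoid the enolisable aldehyde stage being exposed to base, and auxiliary 9 is recovered.

Step 9
Reactants: 16 (S)-lavandulol
Product: 17 (S)-lavandulyl iodide, (5S)-5-(iodomethyl)-2,6-dimethylhepta-2,6-diene
Conditions: PPh3, imidazole, I2, CH2Cl2, 0 °C → rt, dark
Reagents that add atoms: iodine, II
Why: Appel iodination of a primary alcohol through the alkoxyphosphonium salt; substitution is at CH2, so the adjacent stereocentre is untouched, and the alkenes are inert to the phosphonium reagent.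

Step 10
Reactants: 18 methyl acetoacetate, 17 (S)-lavandulyl iodide
Product: 20 methyl (6S)-9-methyl-3-oxo-6-(prop-1-en-2-yl)dec-8-enoate, via acetoacetate dianion 19 (not isolated)
Conditions: 18 (1.5 equiv), NaH, THF, 0 °C; n-BuLi, 0 °C; then 17, THF/DMPU, 0 °C → rt; aq NH4Cl
Reagents that add atoms: none
Why: γ-Alkylation of the acetoacetate dianion (Weiler alkylation): the more basic terminal carbanion of 19 displaces the primary iodide by SN2. The stereocentre is β to the reacting carbon and is not involved.

Step 11
Reactants: 20 methyl (6S)-9-methyl-3-oxo-6-(prop-1-en-2-yl)dec-8-enoate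
Product: 21 methyl (6S)-9-methyl-6-(prop-1-en-2-yl)-3-(trimethylsilyloxy)deca-2,8-dienoate (E/Z mixture at C2=C3)
Conditions: TMSCl, Et3N, toluene, rt
Reagents that add atoms: chlorotrimethylsilane, C[Si](C)(C)Cl
Why: O-Silylation of the enol of a β-keto ester under soft enolisation; both alkene isomers converge in the next step.

Step 12
Reactants: 21 methyl (6S)-9-methyl-6-(prop-1-en-2-yl)-3-(trimethylsilyloxy)deca-2,8-dienoate
Product: 23 (3Z,6R)-1-methoxy-9-methyl-6-(prop-1-en-2-yl)-1,3-bis(trimethylsilyloxy)deca-1,3,8-triene, via lithium dienolate 22 (not isolated)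
Conditions: LDA, THF, −78 °C; then TMSCl, −78 °C → rt; pentane, filtration, used crude
Reagents that add atoms: chlorotrimethylsilane, C[Si](C)(C)Cl
Why: Kinetic γ-deprotonation of the vinylogous ester and O-silylation of the ester dienolate, the standard second stage of a 1,3-bis(silyloxy)diene preparation. The alkyl group ends up on the outside of the diene (3Z), the geometry a cycloaddition needs.

Step 13
Reactants: 8 (2S)-2-[4-(tert-butyldimethylsilyloxy)-2-methoxyphenyl]-5-(phenylsulfinyl)-2,3-dihydro-4H-pyran-4-one, 23 (3Z,6R)-1-methoxy-9-methyl-6-(prop-1-en-2-yl)-1,3-bis(trimethylsilyloxy)deca-1,3,8-triene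
Product: 27 (2S)-2-[4-(tert-butyldimethylsilyloxy)-2-methoxyphenyl]-5,7-dihydroxy-8-[(2R)-5-methyl-2-(prop-1-en-2-yl)hex-4-en-1-yl]-2,3-dihydro-4H-chromen-4-one, via sulfinyl cycloadduct 24 (not isolated), via methoxy dihydrochromenone 25 (not isolated), via bis(trimethylsilyl) ether 26 (not isolated)
Conditions: 23 (2 equiv), toluene, 0 → 60 °C; then 0.5 M HCl, THF, 0 °C
Reagents that add atoms: none
Why: Normal-demand Diels–Alder reaction: the C5=C6 bond of 8, activated by both the ketone and the sulfinyl group, takes up the very electron-rich diene 23; the closest known reaction type is the benzannulation of 1,3-bis(silyloxy)dienes with α-sulfinyl enones and sulfinylquinones followed by sulfoxide elimination. Ring A closes by the [4+2] cycloaddition itself, suprafacial on both partners, forming C8–C8a and C4a–C5 in one six-membered transition state that is probably asynchronous with C8–C8a leading. The selectivity needed is regiochemical, lavandulyl at C8: the alkyl-bearing terminus of 23 has the largest HOMO coefficient, and C6 of 8, β to both C=O and S=O and the only unsubstituted alkene carbon, has the largest LUMO coefficient, so electronic and steric preferences agree and the ketene acetal carbon goes to C4a. Suprafacial addition leaves the C8a hydrogen cis to the sulfinyl group in 24, the geometry of the five-centre syn-elimination, and since this is the only β-hydrogen, warming can only restore C4a=C8a and give 25. This elimination is thermal and neutral and precedes the release of any ring-A carbonyl, so O1 is never β to an enolate and ring C cannot open. Dilute acid then ionises the C5 methoxy group, the more basic of the two ketal oxygens, to a cation that is the C8-protonated arene; loss of that proton gives 26, and the two aryl trimethylsilyl ethers hydrolyse to 27 while the bulkier silyl ether on ring B stays. No stereocentre is made: the transient centres of 24 (C4a, C5, C8, C8a and sulfur) are erased, so endo/exo and facial selectivity do not matter, and C2 and C2'' are spectators.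

Step 14
Reactants: 27 leachianone A 4'-O-tert-butyldimethylsilyl ether
Product: 28 leachianone A, (2S)-5,7-dihydroxy-2-(4-hydroxy-2-methoxyphenyl)-8-[(2R)-5-methyl-2-(prop-1-en-2-yl)hex-4-en-1-yl]-2,3-dihydro-4H-chromen-4-one
Conditions: TBAF, AcOH (1:1), THF, 0 °C
Reagents that add atoms: none
Why: Fluoride cleavage of an aryl silyl ether, buffered with acetic acid so that the medium is never basic enough to enolise C3 and open ring C, and never acidic enough to add the C7 hydroxyl to the side-chain alkenes.

## Compound list

1 | 4-hydroxy-2-methoxybenzaldehyde | COc1cc(O)ccc1C=O | starting material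
2 | 4-(tert-butyldimethylsilyloxy)-2-methoxybenzaldehyde | COc1cc(O[Si](C)(C)C(C)(C)C)ccc1C=O | intermediate
3 | (E)-1-methoxy-3-(trimethylsilyloxy)buta-1,3-diene (Danishefsky's diene) | CO/C=C/C(=C)O[Si](C)(C)C | starting material
4 | (1E,5S)-5-[4-(tert-butyldimethylsilyloxy)-2-methoxyphenyl]-1-methoxy-5-(trimethylsilyloxy)pent-1-en-3-one | CO/C=C/C(=O)C[C@H](O[Si](C)(C)C)c1ccc(O[Si](C)(C)C(C)(C)C)cc1OC | intermediate (not isolated)
5 | (2S)-2-[4-(tert-butyldimethylsilyloxy)-2-methoxyphenyl]-2,3-dihydro-4H-pyran-4-one | O=C1C[C@@H](c2ccc(O[Si](C)(C)C(C)(C)C)cc2OC)OC=C1 | intermediate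
6 | (2S)-2-[4-(tert-butyldimethylsilyloxy)-2-methoxyphenyl]-5-iodo-2,3-dihydro-4H-pyran-4-one | O=C1C[C@@H](c2ccc(O[Si](C)(C)C(C)(C)C)cc2OC)OC=C1I | intermediate
7 | (2S)-2-[4-(tert-butyldimethylsilyloxy)-2-methoxyphenyl]-5-(phenylsulfanyl)-2,3-dihydro-4H-pyran-4-one | O=C1C[C@@H](c2ccc(O[Si](C)(C)C(C)(C)C)cc2OC)OC=C1Sc1ccccc1 | intermediate
8 | (2S)-2-[4-(tert-butyldimethylsilyloxy)-2-methoxyphenyl]-5-(phenylsulfinyl)-2,3-dihydro-4H-pyran-4-one, both sulfur epimers | O=C1C[C@@H](c2ccc(O[Si](C)(C)C(C)(C)C)cc2OC)OC=C1S(=O)c1ccccc1 | intermediate
9 | (4S)-4-benzyl-1,3-oxazolidin-2-one | O=C1OC[C@H](Cc2ccccc2)N1 | starting material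
10 | 3-methylbut-2-enoyl chloride | CC(C)=CC(=O)Cl | starting material
11 | lithium (4S)-4-benzyl-2-oxo-1,3-oxazolidin-3-ide | [Li+].O=C1OC[C@H](Cc2ccccc2)[N-]1 | intermediate (not isolated)
12 | (4S)-4-benzyl-3-(3-methylbut-2-enoyl)-1,3-oxazolidin-2-one | CC(C)=CC(=O)N1C(=O)OC[C@@H]1Cc1ccccc1 | intermediate
13 | 1-bromo-3-methylbut-2-ene (prenyl bromide) | CC(C)=CCBr | starting material
14 | sodium (Z)-dienolate of 12 | [Na+].C=C(C)/C=C(\[O-])N1C(=O)OC[C@@H]1Cc1ccccc1 | intermediate (not isolated)
15 | (4S)-4-benzyl-3-[(2S)-5-methyl-2-(prop-1-en-2-yl)hex-4-enoyl]-1,3-oxazolidin-2-one | C=C(C)[C@H](CC=C(C)C)C(=O)N1C(=O)OC[C@@H]1Cc1ccccc1 | intermediate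
16 | (S)-lavandulol, (2S)-5-methyl-2-(prop-1-en-2-yl)hex-4-en-1-ol | C=C(C)[C@H](CC=C(C)C)CO | intermediate
17 | (S)-lavandulyl iodide, (5S)-5-(iodomethyl)-2,6-dimethylhepta-2,6-diene | C=C(C)[C@H](CC=C(C)C)CI | intermediate
18 | methyl acetoacetate | COC(=O)CC(C)=O | starting material
19 | sodium lithium dianion of methyl acetoacetate | [Na+].[Li+].C=C([O-])C=C([O-])OC | intermediate (not isolated)
20 | methyl (6S)-9-methyl-3-oxo-6-(prop-1-en-2-yl)dec-8-enoate | COC(=O)CC(=O)CC[C@H](C(C)=C)CC=C(C)C | intermediate
21 | methyl (6S)-9-methyl-6-(prop-1-en-2-yl)-3-(trimethylsilyloxy)deca-2,8-dienoate, E/Z mixture at C2=C3 | COC(=O)C=C(O[Si](C)(C)C)CC[C@H](C(C)=C)CC=C(C)C | intermediate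
22 | lithium dienolate of 21 (γ-deprotonated) | [Li+].COC([O-])=CC(O[Si](C)(C)C)=CC[C@H](C(C)=C)CC=C(C)C | intermediate (not isolated)
23 | (3Z,6R)-1-methoxy-9-methyl-6-(prop-1-en-2-yl)-1,3-bis(trimethylsilyloxy)deca-1,3,8-triene | COC(O[Si](C)(C)C)=C/C(O[Si](C)(C)C)=C/C[C@H](C(C)=C)CC=C(C)C | intermediate
24 | (2S)-2-[4-(tert-butyldimethylsilyloxy)-2-methoxyphenyl]-5-methoxy-8-[(2R)-5-methyl-2-(prop-1-en-2-yl)hex-4-en-1-yl]-4a-(phenylsulfinyl)-5,7-bis(trimethylsilyloxy)-2,3,4a,5,8,8a-hexahydro-4H-chromen-4-one, cis ring fusion, mixture at C4a, C5, C8, C8a and sulfur | C=C(C)[C@H](CC=C(C)C)CC1C(O[Si](C)(C)C)=CC(OC)(O[Si](C)(C)C)C2(S(=O)c3ccccc3)C(=O)C[C@@H](c3ccc(O[Si](C)(C)C(C)(C)C)cc3OC)OC12 | intermediate (not isolated)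
25 | (2S)-2-[4-(tert-butyldimethylsilyloxy)-2-methoxyphenyl]-5-methoxy-8-[(2R)-5-methyl-2-(prop-1-en-2-yl)hex-4-en-1-yl]-5,7-bis(trimethylsilyloxy)-2,3,5,8-tetrahydro-4H-chromen-4-one, mixture at C5 and C8 | C=C(C)[C@H](CC=C(C)C)CC1C(O[Si](C)(C)C)=CC(OC)(O[Si](C)(C)C)C2=C1O[C@H](c1ccc(O[Si](C)(C)C(C)(C)C)cc1OC)CC2=O | intermediate (not isolated)
26 | (2S)-2-[4-(tert-butyldimethylsilyloxy)-2-methoxyphenyl]-8-[(2R)-5-methyl-2-(prop-1-en-2-yl)hex-4-en-1-yl]-5,7-bis(trimethylsilyloxy)-2,3-dihydro-4H-chromen-4-one | C=C(C)[C@H](CC=C(C)C)Cc1c(O[Si](C)(C)C)cc(O[Si](C)(C)C)c2c1O[C@H](c1ccc(O[Si](C)(C)C(C)(C)C)cc1OC)CC2=O | intermediate (not isolated)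
27 | leachianone A 4'-O-tert-butyldimethylsilyl ether, (2S)-2-[4-(tert-butyldimethylsilyloxy)-2-methoxyphenyl]-5,7-dihydroxy-8-[(2R)-5-methyl-2-(prop-1-en-2-yl)hex-4-en-1-yl]-2,3-dihydro-4H-chromen-4-one | C=C(C)[C@H](CC=C(C)C)Cc1c(O)cc(O)c2c1O[C@H](c1ccc(O[Si](C)(C)C(C)(C)C)cc1OC)CC2=O | intermediate
28 | leachianone A | C=C(C)[C@H](CC=C(C)C)Cc1c(O)cc(O)c2c1O[C@H](c1ccc(O)cc1OC)CC2=O | target

## Step count and least certain steps

Total: 14 steps. Longest linear sequence: 9 steps (steps 6–12, then 13 and 14); the pyranone branch (steps 1–5) joins at step 13.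

Step 13 (key step).
- What may go wrong: the oxygen at C6 of 8 donates into the alkene and lowers its dienophilicity, so the diene may be consumed by desilylation or silyl migration faster than it adds. The sulfenic acid released can also protonate remaining diene, which is why 23 is used in excess. If acid reaches adduct 24 before the sulfoxide has left, retro-Claisen cleavage of the C4a–C5 bond would undo the ring closure. On aromatisation, departure of the silyloxy group in place of the methoxy group would leave a C5 methyl ether.
- Fallback, from 8 and 23, returning at 27: the two bonds are made one at a time. A ZnBr2-promoted Mukaiyama–Michael addition of the diene terminus to C6 of 8 at low temperature, followed by aqueous work-up, would give the keto ester F1. Warming in toluene removes the sulfoxide by the same syn-elimination and gives the 6-substituted dihydropyranone F2. Mg(OMe)2 in MeOH then deprotonates the carbon between the ring and the ketone, and the extended enolate acylates C4a with the ester (Claisen cyclisation); enolisation gives 27.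

Step 10.
- What may go wrong: the iodide is β-branched and its β-hydrogen is allylic, so E2 elimination to a conjugated diene by the strongly basic dianion may outrun substitution.
- Fallback, from 17, returning at 20: alkylation of the much less basic monoanion of ethyl acetoacetate (NaH, DMF, 60 °C) gives F3. Krapcho dealkoxycarbonylation (LiCl, wet DMSO, 150 °C) gives methyl ketone F4. Carboxylation at the methyl group (NaH, dimethyl carbonate, THF, reflux) gives 20.

Step 2.
- What may go wrong: the aldehyde carries two donor groups and an ortho substituent, so catalysed addition may be slow and an uncatalysed or silyl-cation-catalysed background reaction may erode the enantioselectivity.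
- Fallback, from 2, returning at 5: a boron aldol reaction of (E)-4-methoxybut-3-en-2-one through its Ipc2B enolate (Ipc2BCl, Et3N; antipode chosen for Si-face addition) gives hydroxy enone F5. Acid (TFA, CH2Cl2) cyclises F5 to 5; the enantiomeric purity can be raised by crystallisation of 5 or 6.

Step 4.
- What may go wrong: sulfur may bind the catalyst and slow turnover, and transfer of the thiolate to a hindered α-keto vinyl palladium species may be slow enough for protodeiodination back to 5.
- Fallback, from 5, returning at 7 (skipping 6): direct electrophilic sulfenylation with PhSCl in CH2Cl2 at −78 °C gives the chloro sulfide F6, which loses HCl on addition of Et3N. The known weakness of this variant is competing sulfenylation of ring B, which is the reason it is not the first choice.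

## Further compounds

F1 | step 13 | methyl 4-{6-[4-(tert-butyldimethylsilyloxy)-2-methoxyphenyl]-4-oxo-3-(phenylsulfinyl)tetrahydro-2H-pyran-2-yl}-9-methyl-3-oxo-6-(prop-1-en-2-yl)dec-8-enoate, aryl-bearing ring carbon as in 8, side-chain centre as in 20, other centres mixed | COC(=O)CC(=O)C(C[C@H](C(C)=C)CC=C(C)C)C1O[C@H](c2ccc(O[Si](C)(C)C(C)(C)C)cc2OC)CC(=O)C1S(=O)c1ccccc1
F2 | step 13 | methyl 4-{(2S)-2-[4-(tert-butyldimethylsilyloxy)-2-methoxyphenyl]-4-oxo-3,4-dihydro-2H-pyran-6-yl}-9-methyl-3-oxo-6-(prop-1-en-2-yl)dec-8-enoate, side-chain centre as in 20, C4 of the chain mixed | COC(=O)CC(=O)C(C[C@H](C(C)=C)CC=C(C)C)C1=CC(=O)C[C@@H](c2ccc(O[Si](C)(C)C(C)(C)C)cc2OC)O1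
F3 | step 10 | ethyl (4R)-2-acetyl-7-methyl-4-(prop-1-en-2-yl)oct-6-enoate, mixture at C2 | CCOC(=O)C(C(C)=O)C[C@H](C(C)=C)CC=C(C)C
F4 | step 10 | (5S)-8-methyl-5-(prop-1-en-2-yl)non-7-en-2-one | CC(=O)CC[C@H](C(C)=C)CC=C(C)C
F5 | step 2 | (1E,5S)-5-[4-(tert-butyldimethylsilyloxy)-2-methoxyphenyl]-5-hydroxy-1-methoxypent-1-en-3-one | CO/C=C/C(=O)C[C@H](O)c1ccc(O[Si](C)(C)C(C)(C)C)cc1OC
F6 | step 4 | (2S)-2-[4-(tert-butyldimethylsilyloxy)-2-methoxyphenyl]-6-chloro-5-(phenylsulfanyl)tetrahydro-4H-pyran-4-one, mixture at C5 and C6 | O=C1C[C@@H](c2ccc(O[Si](C)(C)C(C)(C)C)cc2OC)OC(Cl)C1Sc1ccccc1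
A1 | alternative 1 | (3R)-5,7-bis(methoxymethoxy)-3-(3-methylbut-2-enyl)chroman-2-one | O=C1Oc2cc(OCOC)cc(OCOC)c2C[C@H]1CC=C(C)C
A2 | alternative 1 | tert-butyl[2-(bromomethyl)-3,5-bis(methoxymethoxy)phenoxy]dimethylsilane | BrCc1c(O[Si](C)(C)C(C)(C)C)cc(OCOC)cc1OCOC
A3 | alternative 1 | 1-(1H-imidazol-1-yl)-5-methylhex-4-en-1-one | CC(C)=CCCC(=O)n1ccnc1
A4 | alternative 2 | (2S,4S)-4-methoxy-8-[(2R)-lavandulyl]flavan 5,7,4'-tris(tert-butyldimethylsilyl) ether with 2'-methoxy group | C=C(C)[C@H](CC=C(C)C)Cc1c(O[Si](C)(C)C(C)(C)C)cc(O[Si](C)(C)C(C)(C)C)c2c1O[C@H](c1ccc(O[Si](C)(C)C(C)(C)C)cc1OC)C[C@@H]2OC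
A5 | alternative 2 | 4,6-bis(tert-butyldimethylsilyloxy)-2-hydroxy-3-[(2R)-5-methyl-2-(prop-1-en-2-yl)hex-4-en-1-yl]benzaldehyde | C=C(C)[C@H](CC=C(C)C)Cc1c(O[Si](C)(C)C(C)(C)C)cc(O[Si](C)(C)C(C)(C)C)c(C=O)c1O
A6 | alternative 2 | tert-butyl(3-methoxy-4-vinylphenoxy)dimethylsilane | C=Cc1ccc(O[Si](C)(C)C(C)(C)C)cc1OC
A7 | alternative 3 | (2S,4S)-4-(tert-butyldimethylsilyloxy)-8-[(2R)-lavandulyl]-2'-methoxy-5,7,4'-tris(methoxymethoxy)flavan | C=C(C)[C@H](CC=C(C)C)Cc1c(OCOC)cc(OCOC)c2c1O[C@H](c1ccc(OCOC)cc1OC)C[C@@H]2O[Si](C)(C)C(C)(C)C
A8 | alternative 3 | (1S,3S)-3-{2-bromo-4,6-bis(methoxymethoxy)-3-[(2R)-5-methyl-2-(prop-1-en-2-yl)hex-4-en-1-yl]phenyl}-3-(tert-butyldimethylsilyloxy)-1-[2-methoxy-4-(methoxymethoxy)phenyl]propan-1-ol | C=C(C)[C@H](CC=C(C)C)Cc1c(OCOC)cc(OCOC)c(c1Br)[C@@H](O[Si](C)(C)C(C)(C)C)C[C@H](O)c1ccc(OCOC)cc1OC
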